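**Plan**

1. Numbering of the target as a cyclohepta[b]furan-2-one (O1, C2, C3, C3a, C4–C8, C8a). Retrosynthetic cuts: the C3 methyl goes back to an exocyclic methylene; the lactone O1–C8a bond and the free C5–OH go back to one oxygen bridging C5 and C8a; the O8 ester and the C7–acyl bond are cut; the strategic cut removes C4–C5 and C3a–C8a together.
2. Enabling feature: C5 and C8a are both carbinol carbons, 1,4-related across the seven-membered ring and joined on the other side by the oxygenated three-carbon arc C6–C7–C8. Tied through one oxygen, C5–C6–C7–C8–C8a plus that oxygen is a 4-alkoxy-3-oxidopyrylium (from 3-hydroxy-4-pyranone), and C4–C3a is the 2π unit of but-3-yn-2-one, whose acetyl group becomes C3 and its methyl.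
3. Forward: pyranone → ylide → [5+2] cycloaddition gives the cycloheptane and the temporary oxygen bridge (8-oxabicyclo[3.2.1]octane) at once. On the rigid bicycle follow exo hydrogenation (C3a), storage of the side chain as enol triflate, methylenation / enol ether oxidation / 1,4-reduction (C6, C7 ketone, C8–OH), exo addition of a butenoyl anion equivalent (C7), angeloylation and carbonylation.
4. Ring events at the end: the side-chain acid opens the bridge at C8a with inversion, so the lactone closes and C5–OH is set free with retention; convex-face hydrogenation then sets C3.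
5. Stereochemistry: absolute configuration comes from bought (−)-menthol, carried as a menthyloxymethyl group on the ylide oxygen (diastereomer separation after the cycloaddition, group lost in the enol ether oxidation). All other centers are relayed from the two bridgeheads by the bicycle.

Key step: step 2

Remark: 3-hydroxy-4H-pyran-4-one, chloromethyl (1R,2S,5R)-menthyl ether, but-3-yn-2-one, 1-methoxybuta-1,3-diene and angelic acid are taken as purchasable; dimethyldioxirane is used as its acetone solution.

Locants: bicycle atoms C1, C2, C3, C4, C5, C6, C7 become target atoms C5, C6, C7, C8, C8a, C3a, C4. "exo" means on the face of the oxygen bridge, "endo" the opposite face; "menthyl" is (1R,2S,5R)-menthyl.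

**Step 1**
Reactants: 1 3-hydroxy-4H-pyran-4-one
Product: 2 3-(tert-butyldimethylsilyloxy)-4H-pyran-4-one
Conditions: TBSCl, imidazole, DMF, rt
Reagents that add atoms: tert-butyldimethylsilyl chloride, CC(C)(C)[Si](C)(C)Cl
Why: Silyl ether formation at the acidic enolic hydroxyl masks the future oxide, so that the carbonyl oxygen is the only site left for O-alkylation.

**Step 2**
Reactants: 2 3-(tert-butyldimethylsilyloxy)-4H-pyran-4-one; 3 chloromethyl (1R,2S,5R)-menthyl ether; 4 but-3-yn-2-one
Product: 7 6-acetyl-3-[(menthyloxy)methoxy]-8-oxabicyclo[3.2.1]octa-3,6-dien-2-one (bridgehead diastereomer of the SMILES), via pyrylium triflate 5 (not isolated), via oxidopyrylium ylide 6 (not isolated)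
Conditions: 3, AgOTf, CH2Cl2, 0 °C to rt; then 4 (excess), CsF, rt; chromatographic separation of the two bridgehead diastereomers
Reagents that add atoms: none
Why: Silver-assisted O-alkylation of the pyranone carbonyl (the alkoxymethyl counterpart of the methyl triflate alkylation) gives pyrylium 5, fluoride removes the silyl group, and the 4-alkoxy-3-oxidopyrylium 6 (a five-atom, six-electron dipole over C2–O1–C6) adds to the ynone in a concerted, asynchronous, suprafacial [5+2] cycloaddition; the closest known reaction type is the intermolecular cycloaddition of 4-methoxy-3-oxidopyrylium ylides with electron-poor alkenes and alkynes. The two σ-bonds close the cycloheptadiene ring and, in the same event, the 2,5-dihydrofuran ring whose oxygen is the bridge, both by cycloaddition and not by chain cyclization. The new stereocenters are the bridgeheads C1 and C5, cis by necessity; an alkyne has no endo/exo and no facial issue, so only two products can form, which differ in the ylide face used and are diastereomers because of the menthyl group, and the one drawn should be obtained pure after chromatography. The selectivity needed is regiochemical: the enolate-like C2 of the ylide (next to the oxide) must bond to the unsubstituted β-carbon of the ynone and C6 to the acetyl-bearing carbon, which is the polarity-matched orientation normally observed (acceptor-bearing carbon next to the bridgehead remote from the ketone).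

**Step 3**
Reactants: 7 6-acetyl-3-[(menthyloxy)methoxy]-8-oxabicyclo[3.2.1]octa-3,6-dien-2-one
Product: 8 6-endo-acetyl-3-[(menthyloxy)methoxy]-8-oxabicyclo[3.2.1]oct-3-en-2-one
Conditions: H2 (1 atm), Pd/C, EtOAc, 0 °C, stopped after one equivalent
Reagents that add atoms: none
Why: Catalytic hydrogenation takes the strained, acetyl-conjugated C6=C7 bond much faster than the alkoxy-substituted enone and delivers hydrogen from the exo face (that of the oxygen bridge), which places the acetyl group endo and sets C6.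

**Step 4**
Reactants: 8 6-endo-acetyl-3-[(menthyloxy)methoxy]-8-oxabicyclo[3.2.1]oct-3-en-2-one
Product: 9 3-[(menthyloxy)methoxy]-6-endo-[1-(triflyloxy)vinyl]-8-oxabicyclo[3.2.1]oct-3-en-2-one
Conditions: KN(SiMe3)2, THF, −78 °C; then PhNTf2
Reagents that add atoms: N-phenylbis(trifluoromethanesulfonimide), O=S(=O)(N(c1ccccc1)S(=O)(=O)C(F)(F)F)C(F)(F)F
Why: Kinetic enolization of the methyl ketone and O-triflation (enol triflate formation) is site-selective because the ring ketone has no enolizable α-hydrogen (bridgehead on one side, sp2 carbon on the other); it stores the side chain as a carbonylation handle and ends the epimerizability of C6.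

**Step 5**
Reactants: 9 3-[(menthyloxy)methoxy]-6-endo-[1-(triflyloxy)vinyl]-8-oxabicyclo[3.2.1]oct-3-en-2-one
Product: 10 2-methylene-3-[(menthyloxy)methoxy]-6-endo-[1-(triflyloxy)vinyl]-8-oxabicyclo[3.2.1]oct-3-ene
Conditions: Ph3PCH3Br, KOt-Bu, THF, 0 °C to rt
Reagents that add atoms: methyltriphenylphosphonium bromide, C[P+](c1ccccc1)(c1ccccc1)c1ccccc1.[Br-]
Why: Wittig methylenation of the only ketone brings in the carbon of the future C2 methyl group and turns the enol ether into an electron-rich 2-alkoxydiene.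

**Step 6**
Reactants: 10 2-methylene-3-[(menthyloxy)methoxy]-6-endo-[1-(triflyloxy)vinyl]-8-oxabicyclo[3.2.1]oct-3-ene
Product: 12 4-exo-hydroxy-2-methylene-6-endo-[1-(triflyloxy)vinyl]-8-oxabicyclo[3.2.1]octan-3-one, via alkoxy epoxide 11 (not isolated)
Conditions: dimethyldioxirane, acetone/CH2Cl2, −78 to 0 °C; then PPTS, THF/H2O, rt
Reagents that add atoms: dimethyldioxirane, CC1(C)OO1; water, O
Why: Rubottom-type oxidation: the dioxirane epoxidizes the most electron-rich double bond (the enol ether) from the exo face, away from the two-carbon bridge and its endo side chain, and hydrolysis of the alkoxy epoxide gives the C3 ketone and the axial (exo) C4 hydroxyl while releasing the auxiliary as menthol and formaldehyde.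

**Step 7**
Reactants: 12 4-exo-hydroxy-2-methylene-6-endo-[1-(triflyloxy)vinyl]-8-oxabicyclo[3.2.1]octan-3-one
Product: 13 4-exo-hydroxy-2-endo-methyl-6-endo-[1-(triflyloxy)vinyl]-8-oxabicyclo[3.2.1]octan-3-one
Conditions: LiBH(s-Bu)3, THF, −78 °C; aq NH4Cl
Reagents that add atoms: none
Why: Conjugate (1,4) hydride reduction of the β-unsubstituted exo-methylene ketone by the hindered borohydride, then protonation of the enolate from the open exo face, should give the equatorial (also thermodynamically preferred) C2 methyl group, the enol triflate being inert.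

**Step 8**
Reactants: 13 4-exo-hydroxy-2-endo-methyl-6-endo-[1-(triflyloxy)vinyl]-8-oxabicyclo[3.2.1]octan-3-one; 14 1-methoxybuta-1,3-diene
Product: 16 3-exo-[(E)-but-2-enoyl]-2-endo-methyl-6-endo-[1-(triflyloxy)vinyl]-8-oxabicyclo[3.2.1]octane-3-endo,4-exo-diol, via dienyl ether adduct 15 (not isolated)
Conditions: 14, s-BuLi, THF, −78 °C; CeCl3, −78 °C; then 13 (reagent in excess), −78 °C; then 1 M HCl, THF, 0 °C
Reagents that add atoms: water, O
Why: Addition of an acyl anion equivalent (the α-metallated dienyl ether as its weakly basic organocerium reagent) to the ketone should come from the exo (equatorial) direction, because the endo face is closed by the two-carbon bridge and its endo substituent; the new carbon group is then equatorial and the tertiary hydroxyl axial, and acid hydrolysis of the dienyl ether gives the conjugated (E)-butenoyl ketone.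

**Step 9**
Reactants: 16 3-exo-[(E)-but-2-enoyl]-2-endo-methyl-6-endo-[1-(triflyloxy)vinyl]-8-oxabicyclo[3.2.1]octane-3-endo,4-exo-diol; 17 angelic acid
Product: 18 3-exo-[(E)-but-2-enoyl]-3-endo-hydroxy-2-endo-methyl-6-endo-[1-(triflyloxy)vinyl]-8-oxabicyclo[3.2.1]oct-4-exo-yl (Z)-2-methylbut-2-enoate
Conditions: 17, 2,4,6-trichlorobenzoyl chloride, Et3N, toluene, rt; then 16, toluene, 80 °C
Reagents that add atoms: none
Why: Yamaguchi esterification through the mixed anhydride acylates the only secondary hydroxyl (the tertiary one is inert) and is the protocol known to transfer the angeloyl group without Z to E isomerization.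

**Step 10**
Reactants: 18 3-exo-[(E)-but-2-enoyl]-3-endo-hydroxy-2-endo-methyl-6-endo-[1-(triflyloxy)vinyl]-8-oxabicyclo[3.2.1]oct-4-exo-yl (Z)-2-methylbut-2-enoate
Product: 19 2-{4-exo-angeloyloxy-3-exo-[(E)-but-2-enoyl]-3-endo-hydroxy-2-endo-methyl-8-oxabicyclo[3.2.1]oct-6-endo-yl}acrylic acid
Conditions: Pd(OAc)2, PPh3, CO (1 atm), KOAc, DMF/H2O, 50 °C
Reagents that add atoms: carbon monoxide, [C-]#[O+]; water, O
Why: Palladium-catalysed hydroxycarbonylation of the enol triflate (oxidative addition, CO insertion, hydrolysis of the acyl-palladium species) should give the 2-substituted acrylic acid under conditions that leave the esters and the enone untouched.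

**Step 11**
Reactants: 19 2-{4-exo-angeloyloxy-3-exo-[(E)-but-2-enoyl]-3-endo-hydroxy-2-endo-methyl-8-oxabicyclo[3.2.1]oct-6-endo-yl}acrylic acid
Product: 20 (3aS,5R,6S,7S,8S,8aR)-7-[(E)-but-2-enoyl]-5,7-dihydroxy-6-methyl-3-methylene-2-oxooctahydro-2H-cyclohepta[b]furan-8-yl (Z)-2-methylbut-2-enoate
Conditions: Sc(OTf)3 (10 mol %), CH2Cl2, 0 °C to rt
Reagents that add atoms: none
Why: Proposed new method: Lewis-acid-promoted lactonization with ether cleavage, in which Sc(OTf)3 coordinates the bridging oxygen and the endo carboxyl group, held anti-periplanar to the C5–O8 bond, displaces the oxonium oxygen by 5-exo-tet backside attack (inversion at C5, which becomes C8a of the cis-fused lactone), while the bridge oxygen stays on C1 with retention as the free hydroxyl and takes up the acid proton, so that the step is an isomerization; the closest known reaction types are the acid-catalysed 5-exo opening of epoxides and oxetanes by a neighbouring carboxylic acid with inversion and the Lewis-acid cleavage of strained bridged ethers by nucleophiles.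

**Step 12**
Reactants: 20 (3aS,5R,6S,7S,8S,8aR)-7-[(E)-but-2-enoyl]-5,7-dihydroxy-6-methyl-3-methylene-2-oxooctahydro-2H-cyclohepta[b]furan-8-yl (Z)-2-methylbut-2-enoate
Product: 21 (3R,3aS,5R,6S,7S,8S,8aR)-7-[(E)-but-2-enoyl]-5,7-dihydroxy-3,6-dimethyl-2-oxooctahydro-2H-cyclohepta[b]furan-8-yl (Z)-2-methylbut-2-enoate
Conditions: H2 (1 atm), RhCl(PPh3)3, benzene/EtOH, rt
Reagents that add atoms: none
Why: Homogeneous hydrogenation with RhCl(PPh3)3 should reduce the unhindered 1,1-disubstituted exocyclic methylene much faster than the trans-disubstituted enone or the trisubstituted angelate, and adds hydrogen from the convex face of the cis-fused lactone, which puts the C3 methyl group on the concave face as required.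

**Compound list**

1 | 3-hydroxy-4H-pyran-4-one (pyromeconic acid) | O=C1C=COC=C1O | starting material
2 | 3-(tert-butyldimethylsilyloxy)-4H-pyran-4-one | O=C1C=COC=C1O[Si](C)(C)C(C)(C)C | intermediate
3 | chloromethyl (1R,2S,5R)-menthyl ether | C[C@@H]1CC[C@H]([C@@H](C1)OCCl)C(C)C | starting material
4 | but-3-yn-2-one | CC(=O)C#C | starting material
5 | 3-(tert-butyldimethylsilyloxy)-4-[(menthyloxy)methoxy]pyrylium triflate | C[C@@H]1CC[C@H]([C@@H](C1)OCOc2cc[o+]cc2O[Si](C)(C)C(C)(C)C)C(C)C.[O-]S(=O)(=O)C(F)(F)F | intermediate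
6 | 4-[(menthyloxy)methoxy]pyrylium-3-olate (oxidopyrylium ylide) | C[C@@H]1CC[C@H]([C@@H](C1)OCOc2cc[o+]cc2[O-])C(C)C | intermediate
7 | 6-acetyl-3-[(menthyloxy)methoxy]-8-oxabicyclo[3.2.1]octa-3,6-dien-2-one | C[C@@H]1CC[C@H]([C@@H](C1)OCOC2=C[C@@H]3C(C(C)=O)=C[C@@H](O3)C2=O)C(C)C | intermediate
8 | 6-endo-acetyl-3-[(menthyloxy)methoxy]-8-oxabicyclo[3.2.1]oct-3-en-2-one | C[C@@H]1CC[C@H]([C@@H](C1)OCOC2=C[C@@H]3[C@H](C(C)=O)C[C@@H](O3)C2=O)C(C)C | intermediate
9 | 3-[(menthyloxy)methoxy]-6-endo-[1-(triflyloxy)vinyl]-8-oxabicyclo[3.2.1]oct-3-en-2-one | C[C@@H]1CC[C@H]([C@@H](C1)OCOC2=C[C@@H]3[C@H](C(=C)OS(=O)(=O)C(F)(F)F)C[C@@H](O3)C2=O)C(C)C | intermediate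
10 | 2-methylene-3-[(menthyloxy)methoxy]-6-endo-[1-(triflyloxy)vinyl]-8-oxabicyclo[3.2.1]oct-3-ene | C[C@@H]1CC[C@H]([C@@H](C1)OCOC2=C[C@@H]3[C@H](C(=C)OS(=O)(=O)C(F)(F)F)C[C@@H](O3)C2=C)C(C)C | intermediate
11 | 3,4-exo-epoxy-2-methylene-3-[(menthyloxy)methoxy]-6-endo-[1-(triflyloxy)vinyl]-8-oxabicyclo[3.2.1]octane | C[C@@H]1CC[C@H]([C@@H](C1)OCO[C@@]25O[C@H]5[C@@H]3[C@H](C(=C)OS(=O)(=O)C(F)(F)F)C[C@@H](O3)C2=C)C(C)C | intermediate
12 | 4-exo-hydroxy-2-methylene-6-endo-[1-(triflyloxy)vinyl]-8-oxabicyclo[3.2.1]octan-3-one | O[C@H]1[C@@H]2[C@H](C(=C)OS(=O)(=O)C(F)(F)F)C[C@@H](O2)C(=C)C1=O | intermediate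
13 | 4-exo-hydroxy-2-endo-methyl-6-endo-[1-(triflyloxy)vinyl]-8-oxabicyclo[3.2.1]octan-3-one | O[C@H]1[C@@H]2[C@H](C(=C)OS(=O)(=O)C(F)(F)F)C[C@@H](O2)[C@H](C)C1=O | intermediate
14 | 1-methoxybuta-1,3-diene | COC=CC=C | starting material
15 | 3-exo-(1-methoxybuta-1,3-dienyl)-2-endo-methyl-6-endo-[1-(triflyloxy)vinyl]-8-oxabicyclo[3.2.1]octane-3-endo,4-exo-diol | O[C@H]1[C@@H]2[C@H](C(=C)OS(=O)(=O)C(F)(F)F)C[C@@H](O2)[C@H](C)[C@@]1(O)C(OC)=CC=C | intermediate
16 | 3-exo-[(E)-but-2-enoyl]-2-endo-methyl-6-endo-[1-(triflyloxy)vinyl]-8-oxabicyclo[3.2.1]octane-3-endo,4-exo-diol | O[C@H]1[C@@H]2[C@H](C(=C)OS(=O)(=O)C(F)(F)F)C[C@@H](O2)[C@H](C)[C@@]1(O)C(=O)/C=C/C | intermediate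
17 | angelic acid, (Z)-2-methylbut-2-enoic acid | C/C=C(/C)C(=O)O | starting material
18 | 3-exo-[(E)-but-2-enoyl]-3-endo-hydroxy-2-endo-methyl-6-endo-[1-(triflyloxy)vinyl]-8-oxabicyclo[3.2.1]oct-4-exo-yl (Z)-2-methylbut-2-enoate | C/C=C(/C)C(=O)O[C@H]1[C@@H]2[C@H](C(=C)OS(=O)(=O)C(F)(F)F)C[C@@H](O2)[C@H](C)[C@@]1(O)C(=O)/C=C/C | intermediate
19 | 2-{4-exo-angeloyloxy-3-exo-[(E)-but-2-enoyl]-3-endo-hydroxy-2-endo-methyl-8-oxabicyclo[3.2.1]oct-6-endo-yl}acrylic acid | C/C=C(/C)C(=O)O[C@H]1[C@@H]2[C@H](C(=C)C(=O)O)C[C@@H](O2)[C@H](C)[C@@]1(O)C(=O)/C=C/C | intermediate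
20 | (3aS,5R,6S,7S,8S,8aR)-7-[(E)-but-2-enoyl]-5,7-dihydroxy-6-methyl-3-methylene-2-oxooctahydro-2H-cyclohepta[b]furan-8-yl (Z)-2-methylbut-2-enoate | C/C=C(/C)C(=O)O[C@H]1[C@@H]2OC(=O)C(=C)[C@@H]2C[C@@H](O)[C@H](C)[C@@]1(O)C(=O)/C=C/C | intermediate
21 | (3R,3aS,5R,6S,7S,8S,8aR)-7-[(E)-but-2-enoyl]-5,7-dihydroxy-3,6-dimethyl-2-oxooctahydro-2H-cyclohepta[b]furan-8-yl (Z)-2-methylbut-2-enoate | C/C=C(/C)C(=O)O[C@H]1[C@@H]2OC(=O)[C@H](C)[C@@H]2C[C@@H](O)[C@H](C)[C@@]1(O)C(=O)/C=C/C | target

**Count**

Total steps: 12. Longest linear sequence: 12 steps (from 1).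

**Steps most likely to fail**

Step 11 (Proposed new method). The activated bridge may ionize or eliminate instead of being displaced at the bridgehead, and the Lewis acid may trigger an α-ketol shift or Z to E isomerization of the angelate. The fallback uses known chemistry, sets out from 19 and comes back at 20. Me2BBr with Et3N in CH2Cl2 at −78 °C should cleave the bridging ether by SN2 attack of bromide at the less hindered bridgehead (the other one is flanked by the acyloxy-bearing carbon), giving 2-{3-angeloyloxy-6-bromo-4-[(E)-but-2-enoyl]-2,4-dihydroxy-5-methylcycloheptyl}acrylic acid F1, with the bromide inverted and the hydroxyl of the future C8a still on the former bridge face. A Mitsunobu lactonization (PPh3, DIAD, THF) should then close the lactone with inversion at that carbinol to give the 5-epi-bromo lactone F2. Displacement of the bromide with inversion by Bu4NNO2 in DMF, followed by aqueous work-up of the nitrite ester, should restore the C5 hydroxyl with net retention and give 20.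

Step 9. Acylation of the axial hydroxyl next to the quaternary carbon may be slow, which leaves time for Z to E isomerization of the activated angelate. The fallback sets out from 13 and comes back at 18. The much less hindered hydroxyl of ketol 13 should be acylated first under the same Yamaguchi protocol to give 4-exo-angeloyloxy-2-endo-methyl-6-endo-[1-(triflyloxy)vinyl]-8-oxabicyclo[3.2.1]octan-3-one F3. The organocerium reagent from 14 should then add to the ketone from the exo face to give the dienyl ether carbinol F4, and work-up with 1 M HCl should give 18.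

Step 12. Chemoselectivity may be lost (reduction of the butenoyl double bond), or the rhodium hydride may move the exocyclic double bond into the ring. The fallback sets out from 19 and comes back at 21. A carboxylate-directed hydrogenation of the acrylic acid with Ru(OAc)2[(R)-BINAP], H2 (4 atm), MeOH before ring closure should give, under catalyst control, (R)-2-{4-exo-angeloyloxy-3-exo-[(E)-but-2-enoyl]-3-endo-hydroxy-2-endo-methyl-8-oxabicyclo[3.2.1]oct-6-endo-yl}propanoic acid F5. Lactonization as in step 11 (Sc(OTf)3, CH2Cl2) should then give 21 directly.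

**Further compounds**

F1 | step 11 | 2-{3-angeloyloxy-6-bromo-4-[(E)-but-2-enoyl]-2,4-dihydroxy-5-methylcycloheptyl}acrylic acid | C/C=C(/C)C(=O)O[C@H]1[C@@H](O)[C@H](C(=C)C(=O)O)C[C@H](Br)[C@H](C)[C@@]1(O)C(=O)/C=C/C
F2 | step 11 | 5-bromo-7-[(E)-but-2-enoyl]-7-hydroxy-6-methyl-3-methylene-2-oxooctahydro-2H-cyclohepta[b]furan-8-yl (Z)-2-methylbut-2-enoate (C5 epimeric to 20) | C/C=C(/C)C(=O)O[C@H]1[C@@H]2OC(=O)C(=C)[C@@H]2C[C@H](Br)[C@H](C)[C@@]1(O)C(=O)/C=C/C
F3 | step 9 | 4-exo-angeloyloxy-2-endo-methyl-6-endo-[1-(triflyloxy)vinyl]-8-oxabicyclo[3.2.1]octan-3-one | C/C=C(/C)C(=O)O[C@H]1[C@@H]2[C@H](C(=C)OS(=O)(=O)C(F)(F)F)C[C@@H](O2)[C@H](C)C1=O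
F4 | step 9 | 3-endo-hydroxy-3-exo-(1-methoxybuta-1,3-dienyl)-2-endo-methyl-6-endo-[1-(triflyloxy)vinyl]-8-oxabicyclo[3.2.1]oct-4-exo-yl (Z)-2-methylbut-2-enoate | C/C=C(/C)C(=O)O[C@H]1[C@@H]2[C@H](C(=C)OS(=O)(=O)C(F)(F)F)C[C@@H](O2)[C@H](C)[C@@]1(O)C(OC)=CC=C
F5 | step 12 | (R)-2-{4-exo-angeloyloxy-3-exo-[(E)-but-2-enoyl]-3-endo-hydroxy-2-endo-methyl-8-oxabicyclo[3.2.1]oct-6-endo-yl}propanoic acid | C/C=C(/C)C(=O)O[C@H]1[C@@H]2[C@H]([C@@H](C)C(=O)O)C[C@@H](O2)[C@H](C)[C@@]1(O)C(=O)/C=C/C
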